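The readings were computed for an exercise; scatter was added.

The winter run cannot have stopped for lack of starting material: its last reading, 80.9 mM of product at 100 min, still leaves 169 mM of it, and the partner charge less that product comes to 194 mM.

the same everywhere: free catalyst 2.50 mM
- winter: starting material 250 mM; partner 275 mM
- noon: starting material 130 mM; partner 155 mM
- spring: starting material 250 mM; partner 550 mM
- dusk: starting material 500 mM; partner 275 mM
- dawn: starting material 250 mM; partner 1800 mM; time 100 min

| run | time / min | [product] / mM |
|---|---|---|
| winter run | 17 | 34.6 |
| winter run | 33 | 54.9 |
| winter run | 50 | 68.4 |
| winter run | 67 | 74.9 |
| winter run | 83 | 78.5 |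
| winter run | 100 | 80.9 |
| noon run | 17 | 10.2 |
| noon run | 33 | 19.0 |
| noon run | 50 | 26.5 |
| noon run | 67 | 31.4 |
| noon run | 83 | 34.2 |
| noon run | 100 | 38.8 |
| spring run | 17 | 60.5 |
| spring run | 33 | 86.5 |
| spring run | 50 | 101.5 |
| spring run | 67 | 108.6 |
| spring run | 83 | 111.6 |
| spring run | 100 | 109.9 |
| dusk run | 17 | 64.5 |
| dusk run | 33 | 93.9 |
| dusk run | 50 | 110.4 |
| dusk run | 67 | 116.3 |
| dusk run | 83 | 116.4 |
| dusk run | 100 | 120.3 |

(standard deviation of a reading: 0.8 mM)

- Overall: starting material + partner -> product, with free catalyst as catalyst.
- Constant volume, constant temperature.
- "The second partner" is partner.
- An order is taken over about fifteen percent of the charge, up and down.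

- the exponent of [starting material] in the starting rate at the charge of the winter run (at the point where two percent of the starting material have become product) (one fixed amount of product, the same in the runs compared)
- the exponent of [partner] in the starting rate at the charge of the winter run (at the point where two percent of the starting material have become product)
- product in the dawn run at 100 min, as a share of the starting material charged

I read the table along its bottom row and reckoned with charge less product, not with the product made. Twice the partner in the spring run raised the last reading by a factor of 1.36, and twice the starting material in the dusk run raised it by 1.49, so the end point did not scale with either charge.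

The winter row gave 0.199. This is the stopping quotient Q: the square of c(product) over c(starting material) times c(partner), each of the last two reckoned as charge less product, at the last reading. The spring row gave 0.196 and the dusk row 0.246. The noon run was still rising, from 34.2 mM to 38.8 mM, so I set it aside. The dawn run is rich in partner, like the spring run, so I carried the winter value, which the spring row matched, and not the dusk one.

The spring run had flattened by 67 min, and the dawn run holds 3.27 times its partner, so I expected the dawn run to reach its end by 100 min. Solving the quotient for starting material, the limiting reagent there, gave 166 mM, or 66.3 %. The first readings gave apparent orders of 0.899 in starting material and 0.806 in partner, but those flasks were already slowing, so I took each order as near one.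

The forecast gave 1.07 and 1.07 for the orders and 68 % for the dawn run, which is above my share. It used the same form with a quotient of 0.22, having seen “so something stops the reaction”.

The flask gave 1.0, 1.0 and 64.7 %, and the forecast stood within its margins.

    2 free catalyst ⇌ catalyst dimer, settled at all times (148.0 M⁻¹)
    catalyst dimer + starting material + partner → product + catalyst dimer (92.40 M⁻² min⁻¹)
    free catalyst + product → spent catalyst + product (0.2808 M⁻¹ min⁻¹)
    2 partner → lost reagent (0.01338 M⁻¹ min⁻¹)

The dawn run's share puts Q at 0.181, yet Q is no equilibrium constant. The same dawn flask without the conversion of free catalyst into spent catalyst reaches 90.1 % at 100 min, which puts Q at 1.30, far above the flask as it is. The dawn run falls short because product turns free catalyst into spent catalyst, and this step accounts for 72 % of what is missing.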